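**Plan**
- Retrosynthesis: the four O–benzyl bonds are cut first, then C8a–O1 of ring C, which opens the protected flavonol to a 1-(2-bromoaryl)-2-benzyloxy-1,3-diketone. Next come C3–C4 (aldol, C4 carbonyl restored by oxidation), C4–C4a (formylation next to bromine), the side-chain C–C bonds (Grignard, Wittig) and the two ring A C–O bonds (SNAr).
- Enabling feature: O1 joins C8a of ring A to C2, and C2–O1 is the enol form of one carbonyl of the C2–C3–C4 1,3-dicarbonyl unit, so a bromide on C8a lets that enolate oxygen close the pyranone.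
- Forward: ring A is bought as 4-bromo-2,6-difluorobenzaldehyde and dressed (benzyl ethers, C6 chain, formyl group), ring B arrives in an α-benzyloxy ketone, the halves are joined at C3–C4, ring C is closed last, and hydrogenolysis frees the phenols.
- Regiochemistry: the two free ring positions of bromide 9 are equivalent, so the formyl group can enter at one kind of carbon only and the chain must end at C6.
- Stereochemistry: the target has no stereocentre; the E-alkene, the aldol diastereomers and the C3 centre of the diketone are all erased on the way.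

Key step: step 9

Assumption: 2-(benzyloxy)-N-methoxy-N-methylacetamide and 4-(benzyloxy)phenylmagnesium bromide (THF solution) are taken as purchasable; diketone 19 is drawn as the diketo tautomer although it should equilibrate with its enols.

**Step 1**
Reactants: 1 4-bromo-2,6-difluorobenzaldehyde; 2 benzyl alcohol
Product: 4 2,6-bis(benzyloxy)-4-bromobenzaldehyde, via 2-(benzyloxy)-4-bromo-6-fluorobenzaldehyde 3 (not isolated)
Conditions: BnOH (2.3 equiv.), NaH (2.3 equiv.), THF, 0 °C; then 1, 0 to 50 °C
Reagents that add atoms: benzyl alcohol (2), OCc1ccccc1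
Why: Twofold nucleophilic aromatic substitution (SNAr): both fluorines are ortho to the formyl group, which stabilises the Meisenheimer adducts, and fluoride leaves far faster than the para bromide, so sodium benzyloxide should replace both fluorines by way of monoether 3 and leave the bromine in place.

**Step 2**
Reactants: 4 2,6-bis(benzyloxy)-4-bromobenzaldehyde; 5 1-(triphenyl-λ5-phosphanylidene)propan-2-one
Product: 6 (3E)-4-[2,6-bis(benzyloxy)-4-bromophenyl]but-3-en-2-one
Conditions: 5 (1.3 equiv.), toluene, 100 °C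
Reagents that add atoms: 1-(triphenyl-λ5-phosphanylidene)propan-2-one (5), CC(=O)C=P(c1ccccc1)(c1ccccc1)c1ccccc1
Why: Wittig olefination with a ketone-stabilised ylide, which should give the E-enone from the non-enolisable aldehyde; the alkene geometry is of no consequence because the double bond is saturated in step 3.

**Step 3**
Reactants: 6 (3E)-4-[2,6-bis(benzyloxy)-4-bromophenyl]but-3-en-2-one
Product: 8 4-[2,6-bis(benzyloxy)-4-bromophenyl]butan-2-one, via dimethylphenylsilyl enol ether 7 (not isolated)
Conditions: [(Ph3P)CuH]6 (3 mol%), PhMe2SiH (1.5 equiv.), toluene, rt; then 1 M HCl, THF, rt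
Reagents that add atoms: none
Why: Copper hydride catalysed conjugate reduction (1,4-hydrosilylation): the soft Cu–H delivers hydride to the β-carbon only, the enolate is held as silyl enol ether 7 until acidic hydrolysis, and neither the aryl bromide nor the benzyl ethers react with copper hydride, which avoids the hydrogenolysis that H2 over Pd/C would cause.

**Step 4**
Reactants: 8 4-[2,6-bis(benzyloxy)-4-bromophenyl]butan-2-one
Product: 9 4-[2,6-bis(benzyloxy)-4-bromophenyl]-2-methylbutan-2-ol
Conditions: MeMgBr (1.5 equiv.), THF, 0 °C; then aq. NH4Cl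
Reagents that add atoms: methylmagnesium bromide, C[Mg]Br
Why: Grignard 1,2-addition to an unhindered methyl ketone gives the tertiary alcohol, and MeMgBr does not undergo bromine–magnesium exchange with the aryl bromide at 0 °C.

**Step 5**
Reactants: 9 4-[2,6-bis(benzyloxy)-4-bromophenyl]-2-methylbutan-2-ol
Product: 12 2,4-bis(benzyloxy)-6-bromo-3-(3-hydroxy-3-methylbutyl)benzaldehyde, via dilithiated bromide 10 (not isolated), via lithium hemiaminal salt 11 (not isolated)
Conditions: LiN(iPr)2 (2.4 equiv.), THF, −78 °C; DMF (3 equiv.), −78 to −40 °C; then aq. NH4Cl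
Reagents that add atoms: N,N-dimethylformamide, CN(C)C=O
Why: Directed ortho-lithiation followed by formylation: once the alkoxide has formed, the amide base should remove the only kind of ring proton left, the one flanked and acidified by bromine and a benzyloxy group, giving aryllithium 10, which is kept at −78 °C to suppress LiBr loss to an aryne and adds to DMF to give 11, which releases the aldehyde on work-up.

**Step 6**
Reactants: 13 2-(benzyloxy)-N-methoxy-N-methylacetamide; 14 4-(benzyloxy)phenylmagnesium bromide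
Product: 16 2-(benzyloxy)-1-[4-(benzyloxy)phenyl]ethan-1-one, via magnesium hemiaminal chelate 15 (not isolated)
Conditions: 14 (1.2 equiv.), THF, 0 °C; then 1 M HCl
Reagents that add atoms: 4-(benzyloxy)phenylmagnesium bromide (14), Br[Mg]c1ccc(OCc2ccccc2)cc1
Why: Weinreb ketone synthesis: the N-methoxy-N-methylamide takes up one equivalent of the aryl Grignard reagent only, because chelate 15 does not collapse to the ketone before the acidic quench.

**Step 7**
Reactants: 16 2-(benzyloxy)-1-[4-(benzyloxy)phenyl]ethan-1-one; 12 2,4-bis(benzyloxy)-6-bromo-3-(3-hydroxy-3-methylbutyl)benzaldehyde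
Product: 18 2-(benzyloxy)-1-[4-(benzyloxy)phenyl]-3-[2,4-bis(benzyloxy)-6-bromo-3-(3-hydroxy-3-methylbutyl)phenyl]-3-hydroxypropan-1-one (racemic syn/anti mixture), via lithium enolate 17 (not isolated)
Conditions: 16 (1.3 equiv.), LiN(SiMe3)2 (1.3 equiv.), THF, −78 °C; then 12, −78 °C; AcOH quench at −78 °C
Reagents that add atoms: 2-(benzyloxy)-1-[4-(benzyloxy)phenyl]ethan-1-one (16), O=C(COCc1ccccc1)c1ccc(OCc2ccccc2)cc1
Why: Directed aldol addition of a preformed lithium enolate to a non-enolisable aldehyde forms C3–C4, the tertiary alcohol being too weak an acid to quench the enolate and the cold quench guarding against retro-aldol; the two new stereocentres arise without control and are erased in steps 8 and 9.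

**Step 8**
Reactants: 18 2-(benzyloxy)-1-[4-(benzyloxy)phenyl]-3-[2,4-bis(benzyloxy)-6-bromo-3-(3-hydroxy-3-methylbutyl)phenyl]-3-hydroxypropan-1-one
Product: 19 2-(benzyloxy)-1-[2,4-bis(benzyloxy)-6-bromo-3-(3-hydroxy-3-methylbutyl)phenyl]-3-[4-(benzyloxy)phenyl]propane-1,3-dione (racemic; enolisable)
Conditions: Dess–Martin periodinane (1.3 equiv.), NaHCO3, CH2Cl2, 0 °C to rt
Reagents that add atoms: none
Why: Dess–Martin oxidation turns the secondary benzylic carbinol into the C4 ketone under buffered, near-neutral conditions that the tertiary alcohol (not oxidisable), the benzyl ethers and the aryl bromide tolerate, a limited excess of oxidant guarding against further oxidation at C3.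

**Step 9**
Reactants: 19 2-(benzyloxy)-1-[2,4-bis(benzyloxy)-6-bromo-3-(3-hydroxy-3-methylbutyl)phenyl]-3-[4-(benzyloxy)phenyl]propane-1,3-dione
Product: 20 3,5,7-tris(benzyloxy)-2-[4-(benzyloxy)phenyl]-6-(3-hydroxy-3-methylbutyl)-4H-chromen-4-one
Conditions: CuI (10 mol%), 1,10-phenanthroline (20 mol%), Cs2CO3 (2 equiv.), 1,4-dioxane, 90 °C, Ar
Reagents that add atoms: none
Why: Ullmann-type intramolecular C–O coupling, the copper-catalysed O-arylation of 1-(2-haloaryl)-1,3-diketones that is an established way to flavones: Cs2CO3 removes the C3 proton, the diketonate binds phenanthroline-ligated monovalent copper, copper inserts into the C8a–Br bond activated by the ortho carbonyl, and C–O reductive elimination from the aryl copper enolate (trivalent copper) forms C8a–O1 and returns the catalyst. Ring C closes as a six-membered ring by attack of the enolate oxygen on the aromatic carbon, formally 6-exo-trig, through a seven-membered cupracycle that contracts on reductive elimination. No stereocentre is created, and the one at C3 of 19 vanishes as C2=C3 becomes part of the pyranone. The step needs O-arylation by the right oxygen: carbon C3 or the C4 oxygen could reach C8a only through a four-membered ring, so the geometry of 19 leaves the oxygen of the ring B carbonyl as the sole nucleophile that fits. The tertiary alcohol is too hindered to compete in intermolecular etherification, and dry carbonate base under argon should limit retro-Claisen cleavage and protodebromination.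

**Step 10**
Reactants: 20 3,5,7-tris(benzyloxy)-2-[4-(benzyloxy)phenyl]-6-(3-hydroxy-3-methylbutyl)-4H-chromen-4-one
Product: 21 3,5,7-trihydroxy-6-(3-hydroxy-3-methylbutyl)-2-(4-hydroxyphenyl)-4H-chromen-4-one
Conditions: H2 (1 atm), 10% Pd/C, THF–MeOH, rt
Reagents that add atoms: none
Why: Catalytic hydrogenolysis of benzyl ethers cleaves all four O–benzyl bonds to toluene at room temperature under neutral conditions, under which the flavonol C2=C3 bond, the C4 carbonyl and the tertiary alcohol are expected to persist.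

**Compound list**
1 | 4-bromo-2,6-difluorobenzaldehyde | O=Cc1c(F)cc(Br)cc1F | starting material
2 | benzyl alcohol | OCc1ccccc1 | starting material
3 | 2-(benzyloxy)-4-bromo-6-fluorobenzaldehyde (formed in the flask, not isolated) | O=Cc1c(F)cc(Br)cc1OCc1ccccc1 | intermediate
4 | 2,6-bis(benzyloxy)-4-bromobenzaldehyde | O=Cc1c(OCc2ccccc2)cc(Br)cc1OCc1ccccc1 | intermediate
5 | 1-(triphenyl-λ5-phosphanylidene)propan-2-one | CC(=O)C=P(c1ccccc1)(c1ccccc1)c1ccccc1 | starting material
6 | (3E)-4-[2,6-bis(benzyloxy)-4-bromophenyl]but-3-en-2-one | CC(=O)/C=C/c1c(OCc2ccccc2)cc(Br)cc1OCc1ccccc1 | intermediate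
7 | {[4-(2,6-bis(benzyloxy)-4-bromophenyl)but-2-en-2-yl]oxy}dimethyl(phenyl)silane, E/Z mixture (formed in the flask, not isolated) | CC(=CCc1c(OCc2ccccc2)cc(Br)cc1OCc1ccccc1)O[Si](C)(C)c1ccccc1 | intermediate
8 | 4-[2,6-bis(benzyloxy)-4-bromophenyl]butan-2-one | CC(=O)CCc1c(OCc2ccccc2)cc(Br)cc1OCc1ccccc1 | intermediate
9 | 4-[2,6-bis(benzyloxy)-4-bromophenyl]-2-methylbutan-2-ol | CC(C)(O)CCc1c(OCc2ccccc2)cc(Br)cc1OCc1ccccc1 | intermediate
10 | lithium 4-[2,6-bis(benzyloxy)-4-bromo-3-lithiophenyl]-2-methylbutan-2-olate (formed in the flask, not isolated) | [Li]OC(C)(C)CCc1c(OCc2ccccc2)cc(Br)c([Li])c1OCc1ccccc1 | intermediate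
11 | dilithium salt of [2,4-bis(benzyloxy)-6-bromo-3-(3-hydroxy-3-methylbutyl)phenyl](dimethylamino)methanol, racemic (formed in the flask, not isolated) | [Li]OC(C)(C)CCc1c(OCc2ccccc2)cc(Br)c(C(O[Li])N(C)C)c1OCc1ccccc1 | intermediate
12 | 2,4-bis(benzyloxy)-6-bromo-3-(3-hydroxy-3-methylbutyl)benzaldehyde | CC(C)(O)CCc1c(OCc2ccccc2)cc(Br)c(C=O)c1OCc1ccccc1 | intermediate
13 | 2-(benzyloxy)-N-methoxy-N-methylacetamide | CON(C)C(=O)COCc1ccccc1 | starting material
14 | 4-(benzyloxy)phenylmagnesium bromide | Br[Mg]c1ccc(OCc2ccccc2)cc1 | starting material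
15 | bromomagnesium 2-(benzyloxy)-1-[4-(benzyloxy)phenyl]-1-[methoxy(methyl)amino]ethan-1-olate, racemic chelate (formed in the flask, not isolated) | CON(C)C(COCc1ccccc1)(O[Mg]Br)c1ccc(OCc2ccccc2)cc1 | intermediate
16 | 2-(benzyloxy)-1-[4-(benzyloxy)phenyl]ethan-1-one | O=C(COCc1ccccc1)c1ccc(OCc2ccccc2)cc1 | intermediate
17 | lithium (Z)-2-(benzyloxy)-1-[4-(benzyloxy)phenyl]ethen-1-olate, chelated enolate whose geometry has no consequence (formed in the flask, not isolated) | [Li]O/C(=C\OCc1ccccc1)c1ccc(OCc2ccccc2)cc1 | intermediate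
18 | 2-(benzyloxy)-1-[4-(benzyloxy)phenyl]-3-[2,4-bis(benzyloxy)-6-bromo-3-(3-hydroxy-3-methylbutyl)phenyl]-3-hydroxypropan-1-one, racemic syn/anti mixture | CC(C)(O)CCc1c(OCc2ccccc2)cc(Br)c(C(O)C(OCc2ccccc2)C(=O)c2ccc(OCc3ccccc3)cc2)c1OCc1ccccc1 | intermediate
19 | 2-(benzyloxy)-1-[2,4-bis(benzyloxy)-6-bromo-3-(3-hydroxy-3-methylbutyl)phenyl]-3-[4-(benzyloxy)phenyl]propane-1,3-dione, racemic and enolisable | CC(C)(O)CCc1c(OCc2ccccc2)cc(Br)c(C(=O)C(OCc2ccccc2)C(=O)c2ccc(OCc3ccccc3)cc2)c1OCc1ccccc1 | intermediate
20 | 3,5,7-tris(benzyloxy)-2-[4-(benzyloxy)phenyl]-6-(3-hydroxy-3-methylbutyl)-4H-chromen-4-one | CC(C)(O)CCc1c(OCc2ccccc2)cc2oc(-c3ccc(OCc4ccccc4)cc3)c(OCc3ccccc3)c(=O)c2c1OCc1ccccc1 | intermediate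
21 | 3,5,7-trihydroxy-6-(3-hydroxy-3-methylbutyl)-2-(4-hydroxyphenyl)-4H-chromen-4-one (CNP0250430.0, achiral) | CC(C)(O)CCc1c(O)cc2oc(-c3ccc(O)cc3)c(O)c(=O)c2c1O | target

Total steps: 10. Longest linear sequence: 9 (steps 1–5 and 7–10, from compound 1).

**Steps most likely to fail**

Step 5 (ortho-lithiation and formylation). The ortho-bromo aryllithium may lose LiBr to an aryne, the base may metalate a benzylic OCH2 group, or metalation of the electron-rich ring may stay incomplete. The fallback sets out from 9 and comes back at 12 by halogen–magnesium exchange instead of deprotonation. Bromination with NBS (MeCN, 0 °C) can attack only the two equivalent free ring positions and should give 4-[2,6-bis(benzyloxy)-3,4-dibromophenyl]-2-methylbutan-2-ol F1. Treatment with i-PrMgCl·LiCl (2.2 equiv., THF, −20 °C) should first deprotonate the alcohol and then exchange the more hindered, ether-chelated bromine that lies between the benzyloxy group and the other bromine. This would give the chloromagnesium alkoxide of 4-[2,6-bis(benzyloxy)-4-bromo-3-(chloromagnesio)phenyl]-2-methylbutan-2-ol F2, which with DMF and aqueous work-up would give 12.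

Step 9 (copper ring closure). Base may cleave the 2-alkoxy-1,3-diketone by a retro-Claisen path, the bromide may be reduced off, or copper may insert too slowly into a C–Br bond on an electron-rich ring whose ketone is twisted out of plane. The fallback sets out from 19 and comes back at 20 by way of a ring A phenol and classical cyclodehydration. Miyaura borylation (B2pin2, PdCl2(dppf), KOAc, 1,4-dioxane, 80 °C) should give 2-(benzyloxy)-1-[2,4-bis(benzyloxy)-3-(3-hydroxy-3-methylbutyl)-6-(4,4,5,5-tetramethyl-1,3,2-dioxaborolan-2-yl)phenyl]-3-[4-(benzyloxy)phenyl]propane-1,3-dione F3. Mild oxidation (NaBO3·4H2O, THF–H2O, rt) would give 2-(benzyloxy)-1-[2,4-bis(benzyloxy)-6-hydroxy-3-(3-hydroxy-3-methylbutyl)phenyl]-3-[4-(benzyloxy)phenyl]propane-1,3-dione F4. Buffered acid (AcOH, NaOAc, 80 °C) should then close the hemiketal and dehydrate it to 20 without ionising the tertiary alcohol.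

Step 1 (double SNAr on the aldehyde). Benzyloxide may add to the formyl group and transfer hydride (Cannizzaro or Meerwein–Ponndorf type), and the second substitution may stall once the first ether has deactivated the ring. The fallback sets out from 1 and comes back at 4 with a nitrile as the activating group. Oxidative amination (I2, aq. NH3, THF, rt) should give 4-bromo-2,6-difluorobenzonitrile F5. Sodium benzyloxide (THF, 0 to 50 °C) should then substitute twice, by way of 2-(benzyloxy)-4-bromo-6-fluorobenzonitrile F6, to give 2,6-bis(benzyloxy)-4-bromobenzonitrile F7, with no carbonyl group for the alkoxide to attack. Half-reduction with i-Bu2AlH (toluene, −78 °C) and acidic hydrolysis of the imine would give 4.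

**Further compounds**
F1 | step 5 | 4-[2,6-bis(benzyloxy)-3,4-dibromophenyl]-2-methylbutan-2-ol | CC(C)(O)CCc1c(OCc2ccccc2)cc(Br)c(Br)c1OCc1ccccc1
F2 | step 5 | chloromagnesium alkoxide of 4-[2,6-bis(benzyloxy)-4-bromo-3-(chloromagnesio)phenyl]-2-methylbutan-2-ol | CC(C)(O[Mg]Cl)CCc1c(OCc2ccccc2)cc(Br)c([Mg]Cl)c1OCc1ccccc1
F3 | step 9 | 2-(benzyloxy)-1-[2,4-bis(benzyloxy)-3-(3-hydroxy-3-methylbutyl)-6-(4,4,5,5-tetramethyl-1,3,2-dioxaborolan-2-yl)phenyl]-3-[4-(benzyloxy)phenyl]propane-1,3-dione | CC(C)(O)CCc1c(OCc2ccccc2)cc(B2OC(C)(C)C(C)(C)O2)c(C(=O)C(OCc2ccccc2)C(=O)c2ccc(OCc3ccccc3)cc2)c1OCc1ccccc1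
F4 | step 9 | 2-(benzyloxy)-1-[2,4-bis(benzyloxy)-6-hydroxy-3-(3-hydroxy-3-methylbutyl)phenyl]-3-[4-(benzyloxy)phenyl]propane-1,3-dione | CC(C)(O)CCc1c(OCc2ccccc2)cc(O)c(C(=O)C(OCc2ccccc2)C(=O)c2ccc(OCc3ccccc3)cc2)c1OCc1ccccc1
F5 | step 1 | 4-bromo-2,6-difluorobenzonitrile | N#Cc1c(F)cc(Br)cc1F
F6 | step 1 | 2-(benzyloxy)-4-bromo-6-fluorobenzonitrile | N#Cc1c(F)cc(Br)cc1OCc1ccccc1
F7 | step 1 | 2,6-bis(benzyloxy)-4-bromobenzonitrile | N#Cc1c(OCc2ccccc2)cc(Br)cc1OCc1ccccc1
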